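The runs were generated by integration for an exercise; scatter was added.

Partner is conserved by count: in a closed flask each partner that reacts stays on an adduct as one arm, and the tris adduct, as its name says, carries 3 of them. The temperature and the time do not enter this count. With 25.3 mM of partner on 23 mM of starting material in cedar and alder, the count gives 36.7%, and this number, c(partner) over 3 c(starting material), is the partner ceiling: the most tris adduct the charge can pay for, in percent of the starting material charged, a stoichiometric limit. For ash and elm, with 8.00 mM of partner, it comes to 11.6%.

common to all: starting material 23 mM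

| flask | partner | temperature | remark | time |
|---|---|---|---|---|
| south | 4.4 mM | 20 °C | run made earlier |  |
| north | 19 mM | 45 °C | run made earlier |  |
| ash | 8.00 mM | 25 °C |  | 5.0 h |
| cedar | 25.3 mM | 25 °C |  | 5.0 h |
| alder | 25.3 mM | 65 °C |  | 5.0 h |
| elm | 8.00 mM | 65 °C |  | 5.0 h |

- south (time / h: tris adduct / %, starting material / %): 0.667: 0, 28.9; 1.33: 0, 16.2; 2.00: 0, 11.4; 3.00: 0.7, 6.9; 4.00: 0.9, 5.4
- north (time / min: tris adduct / %, starting material / %): 6.00: 0.8, 32.1; 12.0: 2.2, 17.7; 20.0: 5.6, 10.6; 40.0: 11.4, 5.6; 80.0: 17.3, 2.0

(scatter of a reading: 0.5 percentage points)

* all flasks from highest to lowest amount of tris adduct, in percent of the starting material charged, at 5.0 h (ash / cedar / alder / elm)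
* the same order at 30 min (ash / cedar / alder / elm)
* the amount of tris adduct, in percent of the starting material charged of the flask you put first, at 5.0 h
* the amount of tris adduct, in percent of the starting material charged of the flask you put last, at 5.0 h

The earlier runs stayed under this count: the north run, with a ceiling of 27.5%, read 17.3% of tris adduct at 80.0 min. That is 62.8% of its ceiling. The ceiling is a bound and not a yield. In the south run the starting material read 5.4% at 4.00 h, although the partner charge equals 19.1% of it, so at least 75.5% left by a path without partner. I committed to a bound and no more: I expected none of the four flasks above its own ceiling at 5.0 h.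

The forecast, reasoning that “The adduct then forms slowly from this intermediate”, gave alder > cedar > elm > ash at 5.0 h and alder > elm > cedar > ash at 30 min, with 45% for the first flask and 4.5% for the last, so its top stood higher than my ceiling, and there the two reckonings parted.

The flasks gave cedar > alder > elm > ash at 5.0 h and alder > elm > cedar > ash at 30 min, with 23.3% in cedar and 4.20% in ash.

    partner + tris adduct → tetra adduct + by-product (k = 5.90 × 10⁻⁴ L mol⁻¹ s⁻¹, Ea = 53.0 kJ mol⁻¹)
    partner + mono adduct → bis adduct + by-product (k = 0.0170 L mol⁻¹ s⁻¹, Ea = 72.0 kJ mol⁻¹)
    partner + bis adduct → tris adduct + by-product (k = 0.0270 L mol⁻¹ s⁻¹, Ea = 45.0 kJ mol⁻¹)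
    2 starting material → self-condensation product (k = 0.0300 L mol⁻¹ s⁻¹, Ea = 49.0 kJ mol⁻¹)
    starting material + partner → mono adduct + by-product (k = 0.0110 L mol⁻¹ s⁻¹, Ea = 48.0 kJ mol⁻¹)
    (constants at 25 °C)

Cedar's tris adduct reached 63.5% of its ceiling of 36.7%. The loss of 2 starting material to self-condensation product is a part of what carried it there: the same cedar run without that step gave 16.8% instead of 23.3%, and the order of the flasks turned at both times. Elm, under the lower ceiling of 11.6%, stood at 9.44% at 5.00 h, which is 81.4% of that ceiling, with 0.545% of its own partner charge left.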